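**Retrosynthetic overview**

1. The carbons of ring A (the dearomatised ring) are lettered round the ring: a = C(CH3)(geranyl), b = C–OH, c = C–acetyl, d = C=O, e = C–CH2–ring B, f = C–OH. Ring B is the aromatic butyrylphloroglucinol.
2. Enabling feature: ring A is a cyclohexane-1,3,5-trione (oxygen on carbons b, d and f) in which carbons a and c are both α to the carbonyl at b, and carbon a carries exactly one allyl group. The a–b–c unit can therefore enter as geranyl 2-methylacetoacetate (the ester is activating group and geranyl carrier) and the d–e–f unit as a malonyl unit.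
3. 18 ⇒ 13 + 16: the CH2 bridge is made last by reductive arylation of an aminomethylene carbon on carbon e. 13 ⇒ 12: the stereocentre at carbon a is set by stereoablative decarboxylative asymmetric allylation (ester O-geranyl → C-geranyl, CO2 lost).
4. 12 ⇒ 10 ⇒ 4 + 5 + 6: a three-component acylative [3+3] annulation (bonds f–a and c–d, then c–acetyl) builds ring A, its quaternary carbon and its acetyl group in one flask.
5. Ring order: ring B is bought (14) and prenylated; ring A is the only ring formed (step 3).

Key step: step 3

Assumption: ring A compounds are written as one enol tautomer of a rapidly equilibrating set, and CIP descriptors refer to the tautomer drawn (the target centre is R as drawn).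
Assumption: the (R,R)-ligand in step 5 is taken to deliver the required configuration; the sense of induction has to be checked on the first run and the (S,S)-ligand used if it is opposite.

**Step 1**
Reactants: 1 ethyl 2-methyl-3-oxobutanoate; 2 geraniol [(2E)-3,7-dimethylocta-2,6-dien-1-ol]
Product: 3 geranyl 2-methyl-3-oxobutanoate (racemic)
Conditions: 4-(dimethylamino)pyridine (0.2 equiv), toluene, reflux, EtOH distilled off
Reagents that add atoms: none
Why: Transesterification of a β-keto ester under nucleophilic catalysis, driven by removal of ethanol, should leave the allylic alcohol carbon and both alkenes untouched; the configuration of the α-carbon is of no consequence.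

**Step 2**
Reactants: 3 geranyl 2-methyl-3-oxobutanoate
Product: 4 geranyl 2-methyl-3-(trimethylsilyloxy)but-2-enoate (E/Z mixture)
Conditions: Me3SiOTf (1.1 equiv), Et3N (1.5 equiv), CH2Cl2, 0 °C; filtered and used crude
Reagents that add atoms: trimethylsilyl trifluoromethanesulfonate, C[Si](C)(C)OS(=O)(=O)C(F)(F)F
Why: Soft enolisation with O-silylation of a β-keto ester should give the conjugated silyl enol ether, which places the nucleophilicity on the methyl-bearing α-carbon (future carbon a); the enol ether geometry is irrelevant.

**Step 3**
Reactants: 4 geranyl 2-methyl-3-(trimethylsilyloxy)but-2-enoate; 5 malonyl dichloride; 6 acetyl chloride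
Product: 10 geranyl 3-acetyl-2-hydroxy-1-methyl-4,6-dioxocyclohex-2-ene-1-carboxylate (racemic), via acid chloride 7 (not isolated), via trione ester 8 (not isolated), via enol acetate 9 (not isolated)
Conditions: 4 added to 5 (1.05 equiv), CH2Cl2, −40 °C → rt; then Et3N (3.5 equiv), high dilution, 0 °C → rt; then 6 (1.0 equiv), 0 °C; then 4-(dimethylamino)pyridine (10 mol %), rt
Reagents that add atoms: none
Why: Proposed new method: the methyl-bearing enol ether carbon of 4 should attack one acyl chloride of 5 (Mukaiyama-type C-acylation, Me3SiCl lost) to give 7 and the a–f bond, after which Et3N converts the β-keto acyl chloride into an acylketene that is captured by the enol carbon of the neighbouring methyl ketone to form the c–d bond and the stabilised enolate of 8, which 6 O-acetylates to 9 and 4-(dimethylamino)pyridine isomerises to 10 by an O→C acyl shift. The closest known reaction types are the Effenberger cyclisation of ketone silyl enol ethers with malonyl dichloride and the enol ester to 2-acyl-1,3-dione rearrangement, neither of which has been shown on an acyclic 3-silyloxy-2-enoate closing onto a methyl ketone or telescoped in this way. Ring A closes by a 6-(enolendo)-exo-dig C-acylation of the ketene (6-(enolendo)-exo-trig if the acyl chloride reacts directly). Carbon a becomes a stereocentre only when the acetyl group differentiates the two equivalent CH2 groups of achiral 8, so it forms racemic and needs no control because step 5 erases and resets it. The step needs C- over O-acylation and a carbocycle instead of a 2-pyranone: the methyl group on carbon a removes the α-hydrogen that pyranone aromatisation would require, an enol lactone from O-attack can revert to the acylketene by base-induced elimination, and only the trione reaches a stabilised enolate. Chemoselectivity rests on the silyl enol ether being far more nucleophilic than the geranyl alkenes (no Lewis acid, no free HCl) and on the enolate of 10 being too deactivated for a second acetylation.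

**Step 4**
Reactants: 10 geranyl 3-acetyl-2-hydroxy-1-methyl-4,6-dioxocyclohex-2-ene-1-carboxylate; 11 tert-butoxybis(dimethylamino)methane
Product: 12 geranyl 3-acetyl-5-[(dimethylamino)methylidene]-2-hydroxy-1-methyl-4,6-dioxocyclohex-2-ene-1-carboxylate (racemic)
Conditions: 11 (1.1 equiv), CH2Cl2, 0 °C → rt
Reagents that add atoms: none
Why: Condensation of the only remaining active methylene (carbon e, between two carbonyls) with a non-alkylating formamide aminal should give the vinylogous amide (enaminone formation); its carbon is the future bridge CH2 and the group blocks carbon e as an acyl-type substituent for step 5.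

**Step 5**
Reactants: 12 geranyl 3-acetyl-5-[(dimethylamino)methylidene]-2-hydroxy-1-methyl-4,6-dioxocyclohex-2-ene-1-carboxylate
Product: 13 (4S)-2-acetyl-6-[(dimethylamino)methylidene]-4-[(2E)-3,7-dimethylocta-2,6-dien-1-yl]-3-hydroxy-4-methylcyclohex-2-ene-1,5-dione
Conditions: Pd2(dba)3 (2.5 mol %), (R,R)-DACH-phenyl ligand [N,N′-(1R,2R)-cyclohexane-1,2-diylbis(2-diphenylphosphinobenzamide)] (6 mol %), degassed THF, 0 °C → rt
Reagents that add atoms: none
Why: In this decarboxylative asymmetric allylic alkylation (Tsuji–Trost type) zerovalent palladium ionises the geranyl ester and CO2 is lost, so both enantiomers of 12 give the same planar ring A enolate, which is re-allylated at the CH2 terminus of the π-geranyl complex inside the chiral ligand pocket; the ligand sets the configuration at carbon a by telling the acetyl flank from the aminomethylene flank, the acyl-type groups on carbons c and e leave carbon a as the only carbon open to C-allylation, and fast capture of the syn complex should keep the (E)-alkene.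

**Step 6**
Reactants: 14 1-(2,4,6-trihydroxyphenyl)butan-1-one; 15 1-bromo-3-methylbut-2-ene
Product: 16 1-[2,4,6-trihydroxy-3-(3-methylbut-2-en-1-yl)phenyl]butan-1-one
Conditions: 15 (0.9 equiv), 10% aq. KOH, 0 °C
Reagents that add atoms: none
Why: C-alkylation of the acylphloroglucinol phenolate (known mono-C-prenylation) should give one isomer because the two free ring positions of 14 are equivalent; the sub-stoichiometric bromide limits double prenylation.

**Step 7**
Reactants: 13 (4S)-2-acetyl-6-[(dimethylamino)methylidene]-4-geranyl-3-hydroxy-4-methylcyclohex-2-ene-1,5-dione; 16 1-[2,4,6-trihydroxy-3-(3-methylbut-2-en-1-yl)phenyl]butan-1-one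
Product: 18 CNP0227753.1 (target), via arylidene 17 (not isolated)
Conditions: 16 (1.2 equiv), diethyl 2,6-dimethyl-1,4-dihydropyridine-3,5-dicarboxylate (1.3 equiv), AcOH/CH2Cl2 (1:4), 35 °C
Reagents that add atoms: none
Why: Acid-promoted addition–elimination of the single free, strongly nucleophilic ring B carbon at the enaminone carbon (Friedel–Crafts-type exchange of the vinylogous amide, Me2NH lost) should give arylidene 17, whose exocyclic C=C is reduced in situ by hydride transfer from the Hantzsch ester (conjugate reduction of an alkylidene 1,3-dione); the quaternary centre is not involved.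

**Compound list**

1 | ethyl 2-methyl-3-oxobutanoate | CCOC(=O)C(C)C(C)=O | starting material
2 | geraniol, (2E)-3,7-dimethylocta-2,6-dien-1-ol | OC/C=C(\C)CCC=C(C)C | starting material
3 | geranyl 2-methyl-3-oxobutanoate (racemic) | CC(=O)C(C)C(=O)OC/C=C(\C)CCC=C(C)C | intermediate
4 | geranyl 2-methyl-3-(trimethylsilyloxy)but-2-enoate (E/Z mixture at the enol ether) | CC(O[Si](C)(C)C)=C(C)C(=O)OC/C=C(\C)CCC=C(C)C | intermediate
5 | malonyl dichloride (propanedioyl dichloride) | O=C(Cl)CC(=O)Cl | starting material
6 | acetyl chloride | CC(=O)Cl | starting material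
7 | geranyl 2-acetyl-5-chloro-2-methyl-3,5-dioxopentanoate (racemic) | CC(=O)C(C)(C(=O)CC(=O)Cl)C(=O)OC/C=C(\C)CCC=C(C)C | intermediate
8 | geranyl 1-methyl-2,4,6-trioxocyclohexane-1-carboxylate (achiral, enolised in solution) | CC1(C(=O)OC/C=C(\C)CCC=C(C)C)C(=O)CC(=O)CC1=O | intermediate
9 | geranyl 4-acetoxy-1-methyl-2,6-dioxocyclohex-3-ene-1-carboxylate (racemic) | CC(=O)OC1=CC(=O)C(C)(C(=O)OC/C=C(\C)CCC=C(C)C)C(=O)C1 | intermediate
10 | geranyl 3-acetyl-2-hydroxy-1-methyl-4,6-dioxocyclohex-2-ene-1-carboxylate (racemic) | CC(=O)C1=C(O)C(C)(C(=O)OC/C=C(\C)CCC=C(C)C)C(=O)CC1=O | intermediate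
11 | tert-butoxybis(dimethylamino)methane | CN(C)C(N(C)C)OC(C)(C)C | starting material
12 | geranyl 3-acetyl-5-[(dimethylamino)methylidene]-2-hydroxy-1-methyl-4,6-dioxocyclohex-2-ene-1-carboxylate (racemic) | CC(=O)C1=C(O)C(C)(C(=O)OC/C=C(\C)CCC=C(C)C)C(=O)C(=CN(C)C)C1=O | intermediate
13 | (4S)-2-acetyl-6-[(dimethylamino)methylidene]-4-[(2E)-3,7-dimethylocta-2,6-dien-1-yl]-3-hydroxy-4-methylcyclohex-2-ene-1,5-dione | CC(=O)C1=C(O)[C@](C)(C/C=C(\C)CCC=C(C)C)C(=O)C(=CN(C)C)C1=O | intermediate
14 | 1-(2,4,6-trihydroxyphenyl)butan-1-one | CCCC(=O)c1c(O)cc(O)cc1O | starting material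
15 | 1-bromo-3-methylbut-2-ene (prenyl bromide) | CC(C)=CCBr | starting material
16 | 1-[2,4,6-trihydroxy-3-(3-methylbut-2-en-1-yl)phenyl]butan-1-one | CCCC(=O)c1c(O)cc(O)c(CC=C(C)C)c1O | intermediate
17 | arylidene (o-quinone methide type) precursor of the target, ring A carbon e joined to ring B through =CH–, (S) at carbon a as drawn | CCCC(=O)c1c(O)c(CC=C(C)C)c(O)c(C=C2C(=O)[C@@](C)(C/C=C(\C)CCC=C(C)C)C(O)=C(C(C)=O)C2=O)c1O | intermediate
18 | CNP0227753.1, (R) at the quaternary carbon as drawn, (E)-geranyl | CCCC(=O)c1c(O)c(CC=C(C)C)c(O)c(CC2=C(O)[C@@](C)(C/C=C(\C)CCC=C(C)C)C(O)=C(C(C)=O)C2=O)c1O | target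

**Count and risks**

Total step count: 7. Longest linear sequence: 6 steps (1, 2, 3, 4, 5, 7).

Steps most likely to fail:

1. Step 3. Ring closure may be outrun by O-acylation of the methyl ketone enol, by oligomerisation of the transient acylketene, or by retro-Claisen loss of an acyl group from the crowded quaternary carbon of 7. Fallback, from 3 and back at 10: 3 is C-acylated under soft enolisation (MgCl2, pyridine, CH2Cl2, 0 °C) with methyl 3-chloro-3-oxopropanoate to give 1-geranyl 5-methyl 2-acetyl-2-methyl-3-oxopentanedioate F1. Base-mediated Claisen (Dieckmann-type) ring closure of F1 (KOtBu, THF, 0 °C → rt; methyl ketone enolate onto the methyl ester) should give 8, which is isolated and then C-acetylated in a separate flask (6, Et3N, then 4-(dimethylamino)pyridine) to 10.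

2. Step 5. Facial discrimination of the nearly symmetric ring A enolate by the ligand may be insufficient, the π-geranyl complex may lose its E geometry, or the product may re-ionise and erode. Fallback, from 12 and back at 18: decarboxylative allylation with achiral Pd(PPh3)4 (THF, rt) should give the racemic enaminone F2. Amine exchange with (S)-1-phenylethanamine (EtOH, rt) should give two diastereomeric secondary enaminones, the (4S)-configured N-[(1S)-1-phenylethyl] enaminone F3 and the (4R)-configured N-[(1S)-1-phenylethyl] enaminone F4. F3 is separated by crystallisation or chromatography and taken through the conditions of step 7 with 16 in place of 13, where the auxiliary amine is the leaving group, giving 18.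

3. Step 7. Cyclodehydration of the arylidene intermediate onto the neighbouring ring B hydroxyl (xanthene-type closure) may outrun hydride transfer, or the weakly electrophilic vinylogous amide may fail to engage ring B. Fallback, from 13 and back at 18: the aminomethylene group is removed (aq. NaOH, THF/MeOH, 0 °C; hydrolysis to the 2-formyl trione and retro-Claisen loss of formate) to give (4S)-2-acetyl-4-geranyl-3-hydroxy-4-methylcyclohex-2-ene-1,5-dione F5, which is unsubstituted at carbon e. 16 is converted with N,N-dimethylmethyleneiminium iodide (CH2Cl2, rt) into the ring B Mannich base F6. Heating F5 with F6 (1,4-dioxane, 80 °C) should release the ring B o-quinone methide F7, which is trapped by the enol carbon e of F5 to give 18.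

**Further compounds**

F1 | step 3 | 1-geranyl 5-methyl 2-acetyl-2-methyl-3-oxopentanedioate (racemic) | CC(=O)C(C)(C(=O)CC(=O)OC)C(=O)OC/C=C(\C)CCC=C(C)C
F2 | step 5 | racemic 2-acetyl-6-[(dimethylamino)methylidene]-4-geranyl-3-hydroxy-4-methylcyclohex-2-ene-1,5-dione | CC(=O)C1=C(O)C(C)(C/C=C(\C)CCC=C(C)C)C(=O)C(=CN(C)C)C1=O
F3 | step 5 | (4S)-2-acetyl-4-geranyl-3-hydroxy-4-methyl-6-({[(1S)-1-phenylethyl]amino}methylidene)cyclohex-2-ene-1,5-dione | CC(=O)C1=C(O)[C@](C)(C/C=C(\C)CCC=C(C)C)C(=O)C(=CN[C@@H](C)c2ccccc2)C1=O
F4 | step 5 | (4R)-2-acetyl-4-geranyl-3-hydroxy-4-methyl-6-({[(1S)-1-phenylethyl]amino}methylidene)cyclohex-2-ene-1,5-dione | CC(=O)C1=C(O)[C@@](C)(C/C=C(\C)CCC=C(C)C)C(=O)C(=CN[C@@H](C)c2ccccc2)C1=O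
F5 | step 7 | (4S)-2-acetyl-4-geranyl-3-hydroxy-4-methylcyclohex-2-ene-1,5-dione | CC(=O)C1=C(O)[C@](C)(C/C=C(\C)CCC=C(C)C)C(=O)CC1=O
F6 | step 7 | 1-{3-[(dimethylamino)methyl]-2,4,6-trihydroxy-5-(3-methylbut-2-en-1-yl)phenyl}butan-1-one | CCCC(=O)c1c(O)c(CC=C(C)C)c(O)c(CN(C)C)c1O
F7 | step 7 | ring B o-quinone methide, 2-butanoyl-3,5-dihydroxy-6-methylidene-4-(3-methylbut-2-en-1-yl)cyclohexa-2,4-dien-1-one | CCCC(=O)C1=C(O)C(CC=C(C)C)=C(O)C(=C)C1=O
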